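- Start from a ratio: target made over catalyst charged. In Wednesday's flask the last three readings average 39.2 %, and over 0.1 mol% that gives 392, the turnover budget: target made per catalyst charged before the catalyst is lost (the turnover number).

| setting | Wednesday's | Saturday's | flask |
|---|---|---|---|
| substrate | 0.20 M | 0.20 M | 0.20 M |
| free catalyst | 0.1 mol% | 0.1 mol% | 0.1 mol% |
| temperature | 80 °C | 86 °C | 80 °C |
| remark | the very flask that is asked about, followed so far | run made earlier |  |
| time |  |  | 8.0 d |

- Wednesday's (time / d: target / %, substrate / %): 0.625: 24.4, 77.7; 2.08: 37.7, 66.8; 4.00: 38.5, 60.2; 6.00: 40.4, 63.1; 8.00: 38.8, 60.4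
- Saturday's (time / d: target / %, substrate / %): 0.625: 26.6, 74.1; 2.08: 34.5, 66.0; 4.00: 35.2, 63.7; 6.00: 34.7, 65.0; 8.00: 35.3, 66.1

(scatter of a reading: 1 percentage point)

- target, in percent of the substrate first charged, at 8.0 d
- what to do for the largest gain in target; "none" if nothing gains more than 2 percentage points (alpha / delta / theta / eta / none)
- target present, with what was taken out counted in, in percent of the substrate first charged, after theta
- target present, with what was taken out counted in, in percent of the substrate first charged, after eta

- alpha: at 8.0 d take out 90 % of the target then present, then wait 2.5 d
- delta: change nothing and wait 2.5 d more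
- theta: at 8.0 d add free catalyst, 50.0 % of the amount charged, then wait 2.5 d
- eta: at 8.0 d raise the temperature by 25 K, then wait 2.5 d

- removed target is counted in
- the numbers in the tables scatter with a standard deviation of 1 percentage point
- additions bring no volume worth counting

- The decision is what to do with Wednesday's flask at 8.0 d. Substrate still reads 60.4 %, so the stop is either an equilibrium or a lost catalyst, and these readings fit both; my reckoning bets on loss.
- Treat the loss as a small correction: one catalyst goes per 392 turnovers. If both events need the same encounter, [substrate] and [free catalyst] cancel from their ratio, so the budget holds as [substrate] falls.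
- Saturday's flask reads 35.1 %, a budget of 351, less than Wednesday's, so I expect no gain from eta and keep 39.2 % for g4 and for now.
- Theta buys 20 percentage points at most, and the substrate reading has room for it. The wait of 2.5 d is longer than the 0.625 d by which Wednesday's flask read 24.4 %, a reading above that gain. My choice is theta, with g3 near 59.2 %.
- The forecast differs: 39 % now, alpha best, 39 % after theta, 26 % after eta, on the ground that “Extra catalyst doesn't shift the equilibrium”.
- The flask gives 38.2 % now, theta best, 54.9 % after theta and 38.2 % after eta. Theta's gain of 17 points is less than my ceiling.

    substrate + free catalyst → spent catalyst (k = 0.340 L mol⁻¹ h⁻¹, Ea = 82.0 kJ mol⁻¹)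
    substrate + free catalyst → free catalyst + target (k = 130 L mol⁻¹ h⁻¹, Ea = 68.0 kJ mol⁻¹)
    (constants at 80 °C)

- The step from substrate + free catalyst to spent catalyst is the main reason Wednesday's flask stops at 38.2 %: the run without that step reaches 99.3 %. Free catalyst stands at 0.0197 % after 8.00 d, and the budget read again from this flask, 38.2 % over 0.1 mol%, is 382. On the neighbour charged with 0.025 mol%, the budget of 392 gives 9.80 %, and that flask stores 9.56 %.

Readings and results stem from a simulated flask from invented constants, noise included.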